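Cuts: the C4–styryl bond; in each dihydrobenzofuran the C3–aryl bond and the C3–C3a bond; the C2–C7' bond and the C2'–ring F bond.
Enabling feature: O1'–C2'(ring F)–C3'(ring G)–C3a' on ring B is a 5-oxygenated flavanone with its carbonyl carbon pushed out of the ring, so excising that carbon joins C3' to the ring B carbon C3a' and leaves a carboxyl carbon on C3' just where ring G stands; O1–C2(ring B)–C3(ring D)–C3a on ring A repeats the pattern.
Forward: chromone → flavanone carrying ring F (conjugate addition) → 3-diazoflavanone → Wolff contraction to the furan ring on ring B → ring G by decarboxylative arylation → C7' bromide → boronic acid.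
That boronic acid adds to a ring A chromone; the same diazo transfer, contraction and arylation give the second furan ring with ring D; ring E comes last by Suzuki–Miyaura styrylation at C4, then all nine methyl ethers are cleaved.
Stereochemistry: C2' and C2 from the chiral pyridine-oxazoline palladium catalyst in the two conjugate additions; C3' and C3 trans by capture of the benzylic radical anti to the neighbouring aryl group; the E alkene from the E-alkenylboronic acid.

Key step: step 5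

Labels: dihydrobenzofuran 2 has primed locants (O1', C2', C3', C3a', C4'–C7', C7a'); its benzo ring is ring B, ring F is the 2,4-dioxygenated aryl on C2', ring G the 3,5-dioxygenated aryl on C3'. Dihydrobenzofuran 1 has plain locants; its benzo ring is ring A, ring D is the 3,5-dioxygenated aryl on C3, ring E the 4-oxygenated aryl of the styryl group on C4. "DBF-7-yl" stands for the (2S,3S)-2-(2,4-dimethoxyphenyl)-3-(3,5-dimethoxyphenyl)-4-methoxy-2,3-dihydrobenzofuran-7-yl group of compounds 18 and 19. (R)-t-BuPyOx is (R)-4-tert-butyl-2-(pyridin-2-yl)-4,5-dihydro-1,3-oxazole.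

Assumption: (R)-t-BuPyOx is taken to give the 2S flavanones, by analogy with the facial sense this ligand class shows on cyclic enones; if the sense proves opposite, the (S)-ligand is used in steps 3 and 14 and nothing else changes.

Step 1
Reactants: 1 2',6'-dihydroxyacetophenone
Product: 2 1-[2-(benzyloxy)-6-hydroxyphenyl]ethan-1-one
Conditions: BnBr (1.0 equiv), K2CO3, acetone, reflux
Reagents that add atoms: benzyl bromide, BrCc1ccccc1
Why: Williamson etherification should stop at the mono-ether because the remaining phenol is held in a hydrogen bond to the acetyl carbonyl and is far less nucleophilic.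

Step 2
Reactants: 2 1-[2-(benzyloxy)-6-hydroxyphenyl]ethan-1-one
Product: 4 5-(benzyloxy)-4H-chromen-4-one, via enaminone 3 (not isolated)
Conditions: Me2NCH(OMe)2, toluene, 100 °C; evaporate; then AcOH, 100 °C
Reagents that add atoms: N,N-dimethylformamide dimethyl acetal, COC(OC)N(C)C
Why: Enaminone chromone synthesis, in which condensation at the acetyl methyl group is followed by acid-promoted addition of the free phenol to the enaminone and loss of dimethylamine.

Step 3
Reactants: 4 5-(benzyloxy)-4H-chromen-4-one; 5 2,4-dimethoxyphenylboronic acid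
Product: 6 (2S)-5-(benzyloxy)-2-(2,4-dimethoxyphenyl)chroman-4-one
Conditions: 5 (2–3 equiv), Pd(OCOCF3)2 (5 mol %), (R)-t-BuPyOx (6 mol %), NH4PF6 (30 mol %), H2O (5 equiv), ClCH2CH2Cl, 60 °C
Reagents that add atoms: none
Why: Palladium-catalysed asymmetric conjugate addition of an arylboronic acid to a chromone (aryl transfer from boron to divalent palladium, face-selective insertion of the C2=C3 bond, protonolysis of the palladium enolate by water), in which the pyridine-oxazoline ligand sets C2, the later C2', and the excess of 5 makes up for protodeboronation.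

Step 4
Reactants: 6 (2S)-5-(benzyloxy)-2-(2,4-dimethoxyphenyl)chroman-4-one
Product: 8 (2R)-5-(benzyloxy)-3-diazo-2-(2,4-dimethoxyphenyl)chroman-4-one, via trifluoroacetyl ketone 7 (not isolated)
Conditions: LiN(SiMe3)2, THF, −78 °C; CF3CO2CH2CF3, −78 °C; cold aq. HCl work-up, crude used at once; then MsN3, Et3N, H2O (1 equiv), MeCN, 20 °C
Reagents that add atoms: methanesulfonyl azide, CS(=O)(=O)N=[N+]=[N-]
Why: Detrifluoroacetylative diazo transfer (a Regitz-type transfer), in which the kinetic enolate is formed and C-acylated at −78 °C, too cold for retro-oxa-Michael opening to the chalcone, and the resulting 1,3-diketone takes the diazo group from the sulfonyl azide with loss of the trifluoroacetyl group, so that C2 keeps its spatial arrangement (the descriptor becomes R only because the diazo carbon now outranks the aryl group).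

Step 5
Reactants: 8 (2R)-5-(benzyloxy)-3-diazo-2-(2,4-dimethoxyphenyl)chroman-4-one
Product: 11 methyl (2S,3S)-4-(benzyloxy)-2-(2,4-dimethoxyphenyl)-2,3-dihydrobenzofuran-3-carboxylate (trans), via ketene 9 (not isolated), via cis ester 10 (not isolated)
Conditions: hν (365 nm LEDs), degassed MeOH/THF (4:1), 0–10 °C; then NaOMe (0.2 equiv), 20 °C; AcOH quench
Reagents that add atoms: methanol, CO
Why: Excitation of the diazo ketone expels N2 and, because the ring holds the C=O and C=N2 groups s-cis, the ring B carbon C3a' shifts from the carbonyl carbon to C3' as nitrogen leaves, giving the ring-contracted ketene 9, to which methanol adds before the ester enol tautomerises. The closest known reaction type is the photochemical Wolff ring contraction of cyclic 2-diazo ketones, 3-diazochroman-4-ones included. The five-membered O1'–C2'–C3'–C3a'–C7a' ring arises by a 1,2-aryl shift that contracts the pyranone, not by a cyclisation, so no closure mode applies and neither the C2'–O1' bond nor the configuration at C2' is touched. The new stereocentre C3' should be protonated kinetically anti to ring F (cis ester 10) and is then equilibrated by NaOMe to the trans ester, ring F on C2' being the controlling element, while opening of the ester enolate would be a reverse 5-endo-trig process and is not expected. The step needs rearrangement to win over a 1,2-hydride shift from C2' (which would give the flavone) and over O–H insertion; the locked s-cis geometry, the good migratory aptitude of the electron-rich aryl carbon and direct irradiation at a wavelength that only the diazo ketone absorbs should secure this.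

Step 6
Reactants: 11 methyl (2S,3S)-4-(benzyloxy)-2-(2,4-dimethoxyphenyl)-2,3-dihydrobenzofuran-3-carboxylate
Product: 12 (2S,3S)-4-(benzyloxy)-2-(2,4-dimethoxyphenyl)-2,3-dihydrobenzofuran-3-carboxylic acid
Conditions: LiOH·H2O, THF/MeOH/H2O, 20–40 °C; then 1 M HCl to pH 3, 0 °C
Reagents that add atoms: lithium hydroxide, [Li+].[OH-]
Why: Saponification of the methyl ester, in which C2' is safe because loss of the O1' aryloxide from the enolate would again be a reverse 5-endo-trig opening and any epimerisation at C3' is erased in step 7.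

Step 7
Reactants: 12 (2S,3S)-4-(benzyloxy)-2-(2,4-dimethoxyphenyl)-2,3-dihydrobenzofuran-3-carboxylic acid; 13 1-iodo-3,5-dimethoxybenzene
Product: 15 (2S,3S)-4-(benzyloxy)-2-(2,4-dimethoxyphenyl)-3-(3,5-dimethoxyphenyl)-2,3-dihydrobenzofuran, via N-acyloxyphthalimide 14 (not isolated)
Conditions: N-hydroxyphthalimide, i-PrN=C=N-i-Pr, DMAP (cat.), DMA, 20 °C; then, same flask, 13 (1.5 equiv), NiBr2(dme) (10 mol %), 4,4'-di-tert-butyl-2,2'-bipyridine (10 mol %), Zn powder (2 equiv), 20 °C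
Reagents that add atoms: none
Why: Nickel-catalysed decarboxylative cross-electrophile arylation of a redox-active ester, in which single-electron reduction of 14 releases CO2 and the benzylic C3' radical, the aryl–nickel species captures it on the face away from ring F, and reductive elimination should give the trans-2,3-diaryl product.

Step 8
Reactants: 15 (2S,3S)-4-(benzyloxy)-2-(2,4-dimethoxyphenyl)-3-(3,5-dimethoxyphenyl)-2,3-dihydrobenzofuran
Product: 16 (2S,3S)-2-(2,4-dimethoxyphenyl)-3-(3,5-dimethoxyphenyl)-2,3-dihydrobenzofuran-4-ol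
Conditions: H2 (1 atm), Pd/C (10 wt % Pd), EtOAc, 20 °C
Reagents that add atoms: none
Why: Hydrogenolysis of the benzyl aryl ether, stopped at full conversion so that the slower cleavage of the cyclic benzylic C2'–O1' bond does not set in.

Step 9
Reactants: 16 (2S,3S)-2-(2,4-dimethoxyphenyl)-3-(3,5-dimethoxyphenyl)-2,3-dihydrobenzofuran-4-ol
Product: 17 (2S,3S)-7-bromo-2-(2,4-dimethoxyphenyl)-3-(3,5-dimethoxyphenyl)-2,3-dihydrobenzofuran-4-ol
Conditions: 2,4,4,6-tetrabromocyclohexa-2,5-dien-1-one (1.0 equiv), CH2Cl2, −30 → 0 °C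
Reagents that add atoms: 2,4,4,6-tetrabromocyclohexa-2,5-dien-1-one, O=C1C(Br)=CC(Br)(Br)C=C1Br
Why: Electrophilic aromatic bromination with a mild, bulky bromonium donor that reacts with free phenols much faster than with aryl methyl ethers, so that only ring B should be attacked, and at C7', para to the hydroxyl group, in preference to the more crowded ortho position C5'.

Step 10
Reactants: 17 (2S,3S)-7-bromo-2-(2,4-dimethoxyphenyl)-3-(3,5-dimethoxyphenyl)-2,3-dihydrobenzofuran-4-ol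
Product: 18 (2S,3S)-7-bromo-2-(2,4-dimethoxyphenyl)-3-(3,5-dimethoxyphenyl)-4-methoxy-2,3-dihydrobenzofuran
Conditions: MeI, K2CO3, acetone, 50 °C
Reagents that add atoms: iodomethane, CI
Why: Williamson O-methylation, which removes the acidic phenol proton before the halogen–lithium exchange.

Step 11
Reactants: 18 (2S,3S)-7-bromo-2-(2,4-dimethoxyphenyl)-3-(3,5-dimethoxyphenyl)-4-methoxy-2,3-dihydrobenzofuran
Product: 19 [(2S,3S)-2-(2,4-dimethoxyphenyl)-3-(3,5-dimethoxyphenyl)-4-methoxy-2,3-dihydrobenzofuran-7-yl]boronic acid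
Conditions: n-BuLi, THF, −78 °C; B(OiPr)3, −78 → 0 °C; 1 M HCl, 0 °C
Reagents that add atoms: triisopropyl borate, CC(C)OB(OC(C)C)OC(C)C; water, O
Why: Bromine–lithium exchange, borylation of the aryllithium and hydrolysis of the borate, the exchange at −78 °C being faster than deprotonation of the methoxy-flanked ring positions.

Step 12
Reactants: 20 2',6'-dihydroxy-4'-methoxyacetophenone
Product: 21 1-[2-(benzyloxy)-6-hydroxy-4-methoxyphenyl]ethan-1-one
Conditions: BnBr (1.0 equiv), K2CO3, acetone, reflux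
Reagents that add atoms: benzyl bromide, BrCc1ccccc1
Why: Williamson mono-etherification as in step 1, the second phenol being deactivated by its hydrogen bond to the carbonyl group.

Step 13
Reactants: 21 1-[2-(benzyloxy)-6-hydroxy-4-methoxyphenyl]ethan-1-one
Product: 23 5-(benzyloxy)-7-methoxy-4H-chromen-4-one, via enaminone 22 (not isolated)
Conditions: Me2NCH(OMe)2, toluene, 100 °C; evaporate; then AcOH, 100 °C
Reagents that add atoms: N,N-dimethylformamide dimethyl acetal, COC(OC)N(C)C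
Why: Enaminone chromone synthesis as in step 2.

Step 14
Reactants: 19 [(2S,3S)-2-(2,4-dimethoxyphenyl)-3-(3,5-dimethoxyphenyl)-4-methoxy-2,3-dihydrobenzofuran-7-yl]boronic acid; 23 5-(benzyloxy)-7-methoxy-4H-chromen-4-one
Product: 24 (2S)-5-(benzyloxy)-2-(DBF-7-yl)-7-methoxychroman-4-one
Conditions: 23 (2 equiv), Pd(OCOCF3)2 (10 mol %), (R)-t-BuPyOx (12 mol %), NH4PF6 (30 mol %), H2O (5 equiv), ClCH2CH2Cl, 60 °C
Reagents that add atoms: none
Why: Palladium-catalysed asymmetric conjugate addition as in step 3, now with the chromone in excess, in which the ligand and not the remote stereocentres of 19 should decide the face of C2 and make it S.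

Step 15
Reactants: 24 (2S)-5-(benzyloxy)-2-(DBF-7-yl)-7-methoxychroman-4-one
Product: 26 (2R)-5-(benzyloxy)-3-diazo-2-(DBF-7-yl)-7-methoxychroman-4-one, via trifluoroacetyl ketone 25 (not isolated)
Conditions: LiN(SiMe3)2, THF, −78 °C; CF3CO2CH2CF3, −78 °C; cold aq. HCl work-up, crude used at once; then MsN3, Et3N, H2O (1 equiv), MeCN, 20 °C
Reagents that add atoms: methanesulfonyl azide, CS(=O)(=O)N=[N+]=[N-]
Why: Detrifluoroacetylative diazo transfer as in step 4, with kinetic enolate formation at −78 °C protecting C2 from retro-oxa-Michael opening.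

Step 16
Reactants: 26 (2R)-5-(benzyloxy)-3-diazo-2-(DBF-7-yl)-7-methoxychroman-4-one
Product: 28 (2S)-4-(benzyloxy)-2-(DBF-7-yl)-6-methoxy-2,3-dihydrobenzofuran-3-carboxylic acid (C3 epimers), via ketene 27 (not isolated)
Conditions: hν (365 nm LEDs), degassed THF/H2O (10:1), 0–10 °C
Reagents that add atoms: water, O
Why: Photochemical Wolff ring contraction as in step 5, in which the ring A carbon C3a migrates to C3 and water traps the ketene to give the acid directly; the ester checkpoint of step 5 (where enantiomeric purity is measured) is not needed here, and the configuration at C3 is immaterial because step 17 erases it.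

Step 17
Reactants: 28 (2S)-4-(benzyloxy)-2-(DBF-7-yl)-6-methoxy-2,3-dihydrobenzofuran-3-carboxylic acid; 13 1-iodo-3,5-dimethoxybenzene
Product: 30 (2S,3S)-4-(benzyloxy)-3-(3,5-dimethoxyphenyl)-2-(DBF-7-yl)-6-methoxy-2,3-dihydrobenzofuran, via N-acyloxyphthalimide 29 (not isolated)
Conditions: N-hydroxyphthalimide, i-PrN=C=N-i-Pr, DMAP (cat.), DMA, 20 °C; then, same flask, 13 (1.5 equiv), NiBr2(dme) (10 mol %), 4,4'-di-tert-butyl-2,2'-bipyridine (10 mol %), Zn powder (2 equiv), 20 °C
Reagents that add atoms: none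
Why: Nickel-catalysed decarboxylative cross-electrophile arylation as in step 7, in which the C3 radical should be captured anti to the bulky aryl group on C2 so that ring D ends trans to it.

Step 18
Reactants: 30 (2S,3S)-4-(benzyloxy)-3-(3,5-dimethoxyphenyl)-2-(DBF-7-yl)-6-methoxy-2,3-dihydrobenzofuran
Product: 31 (2S,3S)-3-(3,5-dimethoxyphenyl)-2-(DBF-7-yl)-6-methoxy-2,3-dihydrobenzofuran-4-ol
Conditions: H2 (1 atm), Pd/C (10 wt % Pd), EtOAc, 20 °C
Reagents that add atoms: none
Why: Hydrogenolysis of the benzyl aryl ether as in step 8, with no alkene or halide yet present.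

Step 19
Reactants: 31 (2S,3S)-3-(3,5-dimethoxyphenyl)-2-(DBF-7-yl)-6-methoxy-2,3-dihydrobenzofuran-4-ol
Product: 32 (2S,3S)-3-(3,5-dimethoxyphenyl)-2-(DBF-7-yl)-6-methoxy-2,3-dihydrobenzofuran-4-yl trifluoromethanesulfonate
Conditions: Tf2O, pyridine, CH2Cl2, −20 → 0 °C
Reagents that add atoms: trifluoromethanesulfonic anhydride, O=S(=O)(OS(=O)(=O)C(F)(F)F)C(F)(F)F
Why: O-Sulfonylation of the phenol turns the C4 oxygen into a leaving group for cross-coupling, O-triflation being far faster than any reaction at the methoxy-substituted rings.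

Step 20
Reactants: 32 (2S,3S)-3-(3,5-dimethoxyphenyl)-2-(DBF-7-yl)-6-methoxy-2,3-dihydrobenzofuran-4-yl trifluoromethanesulfonate; 33 (E)-2-(4-methoxyphenyl)ethenylboronic acid
Product: 34 (2S,3S)-3-(3,5-dimethoxyphenyl)-2-(DBF-7-yl)-6-methoxy-4-[(E)-2-(4-methoxyphenyl)ethenyl]-2,3-dihydrobenzofuran (nonamethyl ether of the target)
Conditions: Pd(OAc)2 (5 mol %), SPhos (10 mol %), K3PO4, toluene/H2O, 80 °C
Reagents that add atoms: none
Why: Suzuki–Miyaura coupling of the aryl triflate with an alkenylboronic acid, which transfers the alkenyl group with retention and so fixes the E geometry.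

Step 21
Reactants: 34 nonamethyl ether of the target
Product: 35 CNP0397447.1, (2S,3S)-2-[(2S,3S)-2-(2,4-dihydroxyphenyl)-3-(3,5-dihydroxyphenyl)-4-hydroxy-2,3-dihydrobenzofuran-7-yl]-3-(3,5-dihydroxyphenyl)-4-[(E)-2-(4-hydroxyphenyl)ethenyl]-2,3-dihydrobenzofuran-6-ol
Conditions: BBr3 (about 3 equiv per OMe), CH2Cl2, −78 → 20 °C; MeOH at −78 °C, then aq. NaHCO3
Reagents that add atoms: none
Why: Lewis-acid cleavage of all nine aryl methyl ethers with BBr3, the four stereocentres being unaffected and any reversible ionisation of a benzylic C–O bond returning the more stable trans ring.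

Compound list
1 | 2',6'-dihydroxyacetophenone | CC(=O)c1c(O)cccc1O | starting material
2 | 1-[2-(benzyloxy)-6-hydroxyphenyl]ethan-1-one | CC(=O)c1c(O)cccc1OCc1ccccc1 | intermediate
3 | (E)-1-[2-(benzyloxy)-6-hydroxyphenyl]-3-(dimethylamino)prop-2-en-1-one | CN(C)/C=C/C(=O)c1c(O)cccc1OCc1ccccc1 | intermediate
4 | 5-(benzyloxy)-4H-chromen-4-one | O=c1ccoc2cccc(OCc3ccccc3)c12 | intermediate
5 | 2,4-dimethoxyphenylboronic acid | COc1ccc(B(O)O)c(OC)c1 | starting material
6 | (2S)-5-(benzyloxy)-2-(2,4-dimethoxyphenyl)chroman-4-one | O=C1C[C@@H](c2ccc(OC)cc2OC)Oc2cccc(OCc3ccccc3)c21 | intermediate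
7 | (2S)-5-(benzyloxy)-2-(2,4-dimethoxyphenyl)-3-(trifluoroacetyl)chroman-4-one (C3 epimers, in equilibrium with the enol) | O=C1C(C(=O)C(F)(F)F)[C@@H](c2ccc(OC)cc2OC)Oc2cccc(OCc3ccccc3)c21 | intermediate
8 | (2R)-5-(benzyloxy)-3-diazo-2-(2,4-dimethoxyphenyl)chroman-4-one | O=C1C(=[N+]=[N-])[C@@H](c2ccc(OC)cc2OC)Oc2cccc(OCc3ccccc3)c21 | intermediate
9 | (2R)-4-(benzyloxy)-2-(2,4-dimethoxyphenyl)-3-(oxomethylidene)-2,3-dihydrobenzofuran (ketene) | c1ccc(OCc3ccccc3)c2c1O[C@H](c1ccc(OC)cc1OC)C2=C=O | intermediate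
10 | methyl (2S,3R)-4-(benzyloxy)-2-(2,4-dimethoxyphenyl)-2,3-dihydrobenzofuran-3-carboxylate (cis) | c1ccc(OCc3ccccc3)c2c1O[C@H](c1ccc(OC)cc1OC)[C@@H]2C(=O)OC | intermediate
11 | methyl (2S,3S)-4-(benzyloxy)-2-(2,4-dimethoxyphenyl)-2,3-dihydrobenzofuran-3-carboxylate (trans) | c1ccc(OCc3ccccc3)c2c1O[C@H](c1ccc(OC)cc1OC)[C@H]2C(=O)OC | intermediate
12 | (2S,3S)-4-(benzyloxy)-2-(2,4-dimethoxyphenyl)-2,3-dihydrobenzofuran-3-carboxylic acid | c1ccc(OCc3ccccc3)c2c1O[C@H](c1ccc(OC)cc1OC)[C@H]2C(=O)O | intermediate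
13 | 1-iodo-3,5-dimethoxybenzene | COc1cc(I)cc(OC)c1 | starting material
14 | 1,3-dioxoisoindolin-2-yl (2S,3S)-4-(benzyloxy)-2-(2,4-dimethoxyphenyl)-2,3-dihydrobenzofuran-3-carboxylate | c1ccc(OCc3ccccc3)c2c1O[C@H](c1ccc(OC)cc1OC)[C@H]2C(=O)ON1C(=O)c2ccccc2C1=O | intermediate
15 | (2S,3S)-4-(benzyloxy)-2-(2,4-dimethoxyphenyl)-3-(3,5-dimethoxyphenyl)-2,3-dihydrobenzofuran | c1ccc(OCc3ccccc3)c2c1O[C@H](c1ccc(OC)cc1OC)[C@H]2c1cc(OC)cc(OC)c1 | intermediate
16 | (2S,3S)-2-(2,4-dimethoxyphenyl)-3-(3,5-dimethoxyphenyl)-2,3-dihydrobenzofuran-4-ol | c1ccc(O)c2c1O[C@H](c1ccc(OC)cc1OC)[C@H]2c1cc(OC)cc(OC)c1 | intermediate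
17 | (2S,3S)-7-bromo-2-(2,4-dimethoxyphenyl)-3-(3,5-dimethoxyphenyl)-2,3-dihydrobenzofuran-4-ol | Brc1ccc(O)c2c1O[C@H](c1ccc(OC)cc1OC)[C@H]2c1cc(OC)cc(OC)c1 | intermediate
18 | (2S,3S)-7-bromo-2-(2,4-dimethoxyphenyl)-3-(3,5-dimethoxyphenyl)-4-methoxy-2,3-dihydrobenzofuran | Brc1ccc(OC)c2c1O[C@H](c1ccc(OC)cc1OC)[C@H]2c1cc(OC)cc(OC)c1 | intermediate
19 | [(2S,3S)-2-(2,4-dimethoxyphenyl)-3-(3,5-dimethoxyphenyl)-4-methoxy-2,3-dihydrobenzofuran-7-yl]boronic acid | OB(O)c1ccc(OC)c2c1O[C@H](c1ccc(OC)cc1OC)[C@H]2c1cc(OC)cc(OC)c1 | intermediate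
20 | 2',6'-dihydroxy-4'-methoxyacetophenone | CC(=O)c1c(O)cc(OC)cc1O | starting material
21 | 1-[2-(benzyloxy)-6-hydroxy-4-methoxyphenyl]ethan-1-one | CC(=O)c1c(O)cc(OC)cc1OCc1ccccc1 | intermediate
22 | (E)-1-[2-(benzyloxy)-6-hydroxy-4-methoxyphenyl]-3-(dimethylamino)prop-2-en-1-one | CN(C)/C=C/C(=O)c1c(O)cc(OC)cc1OCc1ccccc1 | intermediate
23 | 5-(benzyloxy)-7-methoxy-4H-chromen-4-one | O=c1ccoc2cc(OC)cc(OCc3ccccc3)c12 | intermediate
24 | (2S)-5-(benzyloxy)-2-(DBF-7-yl)-7-methoxychroman-4-one | O=C1C[C@@H](c3ccc(OC)c4c3O[C@H](c3ccc(OC)cc3OC)[C@H]4c3cc(OC)cc(OC)c3)Oc2cc(OC)cc(OCc3ccccc3)c21 | intermediate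
25 | (2S)-5-(benzyloxy)-2-(DBF-7-yl)-7-methoxy-3-(trifluoroacetyl)chroman-4-one (C3 epimers, in equilibrium with the enol) | O=C1C(C(=O)C(F)(F)F)[C@@H](c3ccc(OC)c4c3O[C@H](c3ccc(OC)cc3OC)[C@H]4c3cc(OC)cc(OC)c3)Oc2cc(OC)cc(OCc3ccccc3)c21 | intermediate
26 | (2R)-5-(benzyloxy)-3-diazo-2-(DBF-7-yl)-7-methoxychroman-4-one | O=C1C(=[N+]=[N-])[C@@H](c3ccc(OC)c4c3O[C@H](c3ccc(OC)cc3OC)[C@H]4c3cc(OC)cc(OC)c3)Oc2cc(OC)cc(OCc3ccccc3)c21 | intermediate
27 | (2R)-4-(benzyloxy)-2-(DBF-7-yl)-6-methoxy-3-(oxomethylidene)-2,3-dihydrobenzofuran (ketene) | O(Cc1ccccc1)c1cc(OC)cc2c1C(=C=O)[C@@H](c1ccc(OC)c3c1O[C@H](c1ccc(OC)cc1OC)[C@H]3c1cc(OC)cc(OC)c1)O2 | intermediate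
28 | (2S)-4-(benzyloxy)-2-(DBF-7-yl)-6-methoxy-2,3-dihydrobenzofuran-3-carboxylic acid (C3 epimers) | O(Cc1ccccc1)c1cc(OC)cc2c1C(C(=O)O)[C@@H](c1ccc(OC)c3c1O[C@H](c1ccc(OC)cc1OC)[C@H]3c1cc(OC)cc(OC)c1)O2 | intermediate
29 | 1,3-dioxoisoindolin-2-yl (2S)-4-(benzyloxy)-2-(DBF-7-yl)-6-methoxy-2,3-dihydrobenzofuran-3-carboxylate (C3 epimers) | O(Cc1ccccc1)c1cc(OC)cc2c1C(C(=O)ON1C(=O)c3ccccc3C1=O)[C@@H](c1ccc(OC)c3c1O[C@H](c1ccc(OC)cc1OC)[C@H]3c1cc(OC)cc(OC)c1)O2 | intermediate
30 | (2S,3S)-4-(benzyloxy)-3-(3,5-dimethoxyphenyl)-2-(DBF-7-yl)-6-methoxy-2,3-dihydrobenzofuran | O(Cc1ccccc1)c1cc(OC)cc2c1[C@H](c1cc(OC)cc(OC)c1)[C@@H](c1ccc(OC)c3c1O[C@H](c1ccc(OC)cc1OC)[C@H]3c1cc(OC)cc(OC)c1)O2 | intermediate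
31 | (2S,3S)-3-(3,5-dimethoxyphenyl)-2-(DBF-7-yl)-6-methoxy-2,3-dihydrobenzofuran-4-ol | Oc1cc(OC)cc2c1[C@H](c1cc(OC)cc(OC)c1)[C@@H](c1ccc(OC)c3c1O[C@H](c1ccc(OC)cc1OC)[C@H]3c1cc(OC)cc(OC)c1)O2 | intermediate
32 | (2S,3S)-3-(3,5-dimethoxyphenyl)-2-(DBF-7-yl)-6-methoxy-2,3-dihydrobenzofuran-4-yl trifluoromethanesulfonate | O=S(=O)(Oc1cc(OC)cc2c1[C@H](c1cc(OC)cc(OC)c1)[C@@H](c1ccc(OC)c3c1O[C@H](c1ccc(OC)cc1OC)[C@H]3c1cc(OC)cc(OC)c1)O2)C(F)(F)F | intermediate
33 | (E)-2-(4-methoxyphenyl)ethenylboronic acid | COc1ccc(/C=C/B(O)O)cc1 | starting material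
34 | (2S,3S)-3-(3,5-dimethoxyphenyl)-2-(DBF-7-yl)-6-methoxy-4-[(E)-2-(4-methoxyphenyl)ethenyl]-2,3-dihydrobenzofuran | COc1ccc(/C=C/c2cc(OC)cc3c2[C@H](c2cc(OC)cc(OC)c2)[C@@H](c2ccc(OC)c4c2O[C@H](c2ccc(OC)cc2OC)[C@H]4c2cc(OC)cc(OC)c2)O3)cc1 | intermediate
35 | CNP0397447.1, (2S,3S)-2-[(2S,3S)-2-(2,4-dihydroxyphenyl)-3-(3,5-dihydroxyphenyl)-4-hydroxy-2,3-dihydrobenzofuran-7-yl]-3-(3,5-dihydroxyphenyl)-4-[(E)-2-(4-hydroxyphenyl)ethenyl]-2,3-dihydrobenzofuran-6-ol | Oc1ccc(/C=C/c2cc(O)cc3c2[C@H](c2cc(O)cc(O)c2)[C@@H](c2ccc(O)c4c2O[C@H](c2ccc(O)cc2O)[C@H]4c2cc(O)cc(O)c2)O3)cc1 | target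

Total step count: 21. Longest linear sequence: 19 steps (steps 1–11, then 14–21); steps 12–13 are a two-step branch to chromone 23.

Steps most likely to fail

Step 14. Protodeboronation of the ortho,para-dialkoxy arylboronic acid 19 may outrun aryl transfer to palladium, and insertion of the electron-rich 5,7-dioxygenated chromone may be slow, so that the advanced partner is lost as the arene. The fallback builds the flavanone by aldol chemistry instead of aryl transfer; it sets out from bromide 18 and comes back at 24. Bromine–lithium exchange of 18 (n-BuLi, THF, −78 °C) and quenching with DMF should give (2S,3S)-2-(2,4-dimethoxyphenyl)-3-(3,5-dimethoxyphenyl)-4-methoxy-2,3-dihydrobenzofuran-7-carbaldehyde F4. Claisen–Schmidt condensation of this aldehyde with acetophenone 21 (KOH, EtOH, 20 °C) should give (E)-1-[2-(benzyloxy)-6-hydroxy-4-methoxyphenyl]-3-(DBF-7-yl)prop-2-en-1-one F5. NaOAc in refluxing EtOH closes the chalcone by intramolecular oxa-Michael addition to flavanone 24 together with its C2 epimer (2R)-5-(benzyloxy)-2-(DBF-7-yl)-7-methoxychroman-4-one F6. Because the ring B unit is a single enantiomer, 24 and F6 are diastereomers and should separate on silica; F6 is returned to the chalcone equilibrium under the same conditions and recycled.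

Step 7 (step 17 repeats the reaction on a larger substrate). Capture of the crowded C3' benzylic radical by nickel may be slow, so that reduction to the anion with expulsion of the O1' aryloxide, loss of the C2' hydrogen to give the 2-arylbenzofuran, or capture from both faces take over. The fallback uses two-electron chemistry; it sets out from ester 11 and comes back at 15. Palladium-catalysed α-arylation of the ester enolate (LiNCy2, Pd(dba)2, P(t-Bu)3, 1-bromo-3,5-dimethoxybenzene, toluene, 20 °C) should place ring G anti to ring F and give methyl 4-(benzyloxy)-2-(2,4-dimethoxyphenyl)-3-(3,5-dimethoxyphenyl)-2,3-dihydrobenzofuran-3-carboxylate F1, with the ester cis to ring F. LiAlH4 (THF, 0 °C) reduces it to [4-(benzyloxy)-2-(2,4-dimethoxyphenyl)-3-(3,5-dimethoxyphenyl)-2,3-dihydrobenzofuran-3-yl]methanol F2, and Dess–Martin periodinane oxidises this to 4-(benzyloxy)-2-(2,4-dimethoxyphenyl)-3-(3,5-dimethoxyphenyl)-2,3-dihydrobenzofuran-3-carbaldehyde F3. Tsuji–Wilkinson decarbonylation (RhCl(PPh3)3, stoichiometric, PhCN, 130 °C) replaces the formyl group by hydrogen with retention, which leaves ring G trans to ring F and gives 15.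

Step 21. The Lewis acid may ionise the benzylic C2–O1 and C2'–O1' bonds, and on quenching the acid formed may protonate the stilbene so that ring D closes onto the benzylic cation (a seven-membered ring); incomplete cleavage of nine ethers is the other danger. The fallback demethylates before the alkene is present and finishes under mild base; it sets out from triflate 32 and comes back at 35. BBr3 (CH2Cl2, −78 → 20 °C) on 32 should give (2S,3S)-2-[(2S,3S)-2-(2,4-dihydroxyphenyl)-3-(3,5-dihydroxyphenyl)-4-hydroxy-2,3-dihydrobenzofuran-7-yl]-3-(3,5-dihydroxyphenyl)-6-hydroxy-2,3-dihydrobenzofuran-4-yl trifluoromethanesulfonate F7, the aryl triflate being inert to the reagent. Ac2O and pyridine convert it into the octaacetate of that triflate F8. A Mizoroki–Heck reaction with 4-acetoxystyrene (Pd(OAc)2, P(o-tol)3, Et3N, LiCl, DMF, 90 °C) should give the nonaacetate of the target F9. K2CO3 in degassed MeOH at 0 °C then removes the acetates and gives 35.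

Further compounds
F1 | step 7 | methyl 4-(benzyloxy)-2-(2,4-dimethoxyphenyl)-3-(3,5-dimethoxyphenyl)-2,3-dihydrobenzofuran-3-carboxylate (ring G trans to ring F, C2' as in 11) | c1ccc(OCc3ccccc3)c2c1O[C@H](c1ccc(OC)cc1OC)[C@]2(c1cc(OC)cc(OC)c1)C(=O)OC
F2 | step 7 | [4-(benzyloxy)-2-(2,4-dimethoxyphenyl)-3-(3,5-dimethoxyphenyl)-2,3-dihydrobenzofuran-3-yl]methanol (configuration as in F1) | c1ccc(OCc3ccccc3)c2c1O[C@H](c1ccc(OC)cc1OC)[C@]2(c1cc(OC)cc(OC)c1)CO
F3 | step 7 | 4-(benzyloxy)-2-(2,4-dimethoxyphenyl)-3-(3,5-dimethoxyphenyl)-2,3-dihydrobenzofuran-3-carbaldehyde (configuration as in F1) | c1ccc(OCc3ccccc3)c2c1O[C@H](c1ccc(OC)cc1OC)[C@]2(c1cc(OC)cc(OC)c1)C=O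
F4 | step 14 | (2S,3S)-2-(2,4-dimethoxyphenyl)-3-(3,5-dimethoxyphenyl)-4-methoxy-2,3-dihydrobenzofuran-7-carbaldehyde | O=Cc1ccc(OC)c2c1O[C@H](c1ccc(OC)cc1OC)[C@H]2c1cc(OC)cc(OC)c1
F5 | step 14 | (E)-1-[2-(benzyloxy)-6-hydroxy-4-methoxyphenyl]-3-(DBF-7-yl)prop-2-en-1-one | COc1cc(O)c(C(=O)/C=C/c2ccc(OC)c3c2O[C@H](c2ccc(OC)cc2OC)[C@H]3c2cc(OC)cc(OC)c2)c(OCc2ccccc2)c1
F6 | step 14 | (2R)-5-(benzyloxy)-2-(DBF-7-yl)-7-methoxychroman-4-one (C2 epimer of 24) | O=C1C[C@H](c3ccc(OC)c4c3O[C@H](c3ccc(OC)cc3OC)[C@H]4c3cc(OC)cc(OC)c3)Oc2cc(OC)cc(OCc3ccccc3)c21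
F7 | step 21 | (2S,3S)-2-[(2S,3S)-2-(2,4-dihydroxyphenyl)-3-(3,5-dihydroxyphenyl)-4-hydroxy-2,3-dihydrobenzofuran-7-yl]-3-(3,5-dihydroxyphenyl)-6-hydroxy-2,3-dihydrobenzofuran-4-yl trifluoromethanesulfonate | O=S(=O)(Oc1cc(O)cc2c1[C@H](c1cc(O)cc(O)c1)[C@@H](c1ccc(O)c3c1O[C@H](c1ccc(O)cc1O)[C@H]3c1cc(O)cc(O)c1)O2)C(F)(F)F
F8 | step 21 | octaacetate of F7 (all eight phenols acetylated, configuration unchanged) | O=S(=O)(Oc1cc(OC(C)=O)cc2c1[C@H](c1cc(OC(C)=O)cc(OC(C)=O)c1)[C@@H](c1ccc(OC(C)=O)c3c1O[C@H](c1ccc(OC(C)=O)cc1OC(C)=O)[C@H]3c1cc(OC(C)=O)cc(OC(C)=O)c1)O2)C(F)(F)F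
F9 | step 21 | nonaacetate of 35 (all nine phenols acetylated, E alkene, configuration unchanged) | CC(=O)Oc1ccc(/C=C/c2cc(OC(C)=O)cc3c2[C@H](c2cc(OC(C)=O)cc(OC(C)=O)c2)[C@@H](c2ccc(OC(C)=O)c4c2O[C@H](c2ccc(OC(C)=O)cc2OC(C)=O)[C@H]4c2cc(OC(C)=O)cc(OC(C)=O)c2)O3)cc1
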